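**Plan**

1. Retrosynthesis: the O1–C2 and O1'–C2' bonds of the two pyran rings are cut first (phenol plus benzylic alcohol), then both C2–phenyl and C2'–phenyl bonds (dialdehyde plus two phenyl groups). C2 and C2' are then traced back to the CH2 ends of two vinyl groups, and last the C4'–O bond of the central ether is cut between an allylic alcohol (unit A, the 5-hydroxy half) and a cinnamyl carbonate (unit B, the trimethoxy half).
2. Feature used: in each flavan unit everything beyond C4 (C4') is the C3 methylene and a C2 carbon that bears only phenyl and the ring oxygen O1 (O1'). Once both pyran rings are opened at O1–C2, the halves end in identical CH2–CHO arms, so both phenyl groups and both C2 centres can be added at once to one open-chain dialdehyde.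
3. Forward: one salicylaldehyde from 3,4,5-trimethoxyphenol serves both units. The C4–O–C4' ether is built first on open chains, the two chain ends are then processed in pairs (hydroboration, oxidation, phenyl transfer, desilylation), and the two pyran rings close last and together.
4. Stereochemistry: C4 and C4' (both R) come from one enantiomer of an iridium phosphoramidite catalyst in two allylic substitutions. C2 and C2' are set as (R)-carbinols by a chiral zinc amino-alkoxide and inverted to (S) in the Mitsunobu closure.
5. Protection: TBS on the oxygens that become O1 and O1', TIPS on the C5 oxygen of unit A. Both are removed by fluoride, so no step needs acid, which the doubly benzylic ether would not survive.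

Key step: step 15

Abbreviations: TBS = tert-butyldimethylsilyl; TIPS = triisopropylsilyl; ArA = 2-(TBS-oxy)-4,5-dimethoxy-6-(TIPS-oxy)phenyl; ArB = 2-(TBS-oxy)-4,5,6-trimethoxyphenyl; cod = 1,5-cyclooctadiene; 9-BBN = 9-borabicyclo[3.3.1]nonane; DIAD = diisopropyl azodicarboxylate; L = (Ra,Rc,Rc)-O,O'-(1,1'-binaphthalene-2,2'-diyl) N,N-bis(1-phenylethyl)phosphoramidite. Chain atoms carry flavan numbers from the start (primes for unit B).

Handling: from 8 and 13 onward all intermediates are kept free of acid (Et3N-treated silica), because benzylic and cinnamylic C–O bonds on these tetra-oxygenated rings ionise easily.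

Assumption (sense of induction): L as the (Ra,Rc,Rc) enantiomer is taken to deliver oxygen nucleophiles to the Re face of the aryl-bearing allyl carbon, and the (R)-amino alcohol of step 15 to deliver the zinc-bound aryl group to the Si face of an aldehyde as it does alkyl groups; if a first run shows the opposite sense in either case, the antipodal ligand is used.

**Route**

Step 1
Reactants: 1 3,4,5-trimethoxyphenol
Product: 3 2-hydroxy-4,5,6-trimethoxybenzaldehyde, via 2-(hydroxymethyl)-3,4,5-trimethoxyphenol 2 (not isolated)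
Conditions: MgCl2, Et3N, (CH2O)n, MeCN, reflux; aq. HCl
Reagents that add atoms: paraformaldehyde (as formaldehyde), C=O
Why: Magnesium-mediated ortho-formylation of a phenol (Casnati–Skattebøl reaction), in which the magnesium phenoxide delivers formaldehyde to the ortho carbon and a second formaldehyde oxidises the benzylic alcohol 2 by hydride transfer; the two ortho positions of the symmetric phenol are equivalent, so only one aldehyde can form.

Step 2
Reactants: 3 2-hydroxy-4,5,6-trimethoxybenzaldehyde
Product: 4 2-(tert-butyldimethylsilyloxy)-4,5,6-trimethoxybenzaldehyde (aldehyde of unit B)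
Conditions: TBSCl, imidazole, DMF, rt
Reagents that add atoms: tert-butyldimethylsilyl chloride, CC(C)(C)[Si](C)(C)Cl
Why: Imidazole-promoted silyl ether formation at the only hydroxyl group, which puts the more fluoride-labile silyl group on the oxygen that later becomes O1 or O1'.

Step 3
Reactants: 4 2-(tert-butyldimethylsilyloxy)-4,5,6-trimethoxybenzaldehyde
Product: 5 2-(tert-butyldimethylsilyloxy)-6-hydroxy-4,5-dimethoxybenzaldehyde
Conditions: MgI2·OEt2, toluene, 70 °C; aq. NH4Cl
Reagents that add atoms: none
Why: Chelation-assisted O-demethylation, in which magnesium held between the aldehyde oxygen and the adjacent C6 methoxy oxygen activates only that methyl group for SN2 attack by iodide, while the other two methoxy groups cannot chelate and iodide does not attack the hindered silicon.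

Step 4
Reactants: 5 2-(tert-butyldimethylsilyloxy)-6-hydroxy-4,5-dimethoxybenzaldehyde
Product: 6 2-(tert-butyldimethylsilyloxy)-4,5-dimethoxy-6-(triisopropylsilyloxy)benzaldehyde (aldehyde of unit A)
Conditions: TIPSOTf, 2,6-lutidine, CH2Cl2, 0 °C to rt
Reagents that add atoms: triisopropylsilyl trifluoromethanesulfonate, CC(C)[Si](OS(=O)(=O)C(F)(F)F)(C(C)C)C(C)C
Why: Silyl ether formation with a silyl triflate and a hindered pyridine base, reactive enough for a phenol that is hydrogen bonded to the aldehyde and flanked on both sides; the bulkier silyl group marks the oxygen that becomes the C5 hydroxyl.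

Step 5
Reactants: 6 2-(tert-butyldimethylsilyloxy)-4,5-dimethoxy-6-(triisopropylsilyloxy)benzaldehyde
Product: 7 ethyl (E)-3-ArA-prop-2-enoate
Conditions: Ph3P=CHCO2Et, toluene, 100 °C
Reagents that add atoms: ethyl (triphenylphosphoranylidene)acetate, CCOC(=O)C=P(c1ccccc1)(c1ccccc1)c1ccccc1
Why: Wittig olefination with a stabilised ylide, which is neutral (no silyl loss or migration) and gives the (E)-alkene; the small aldehyde hydrogen keeps the carbonyl carbon accessible despite the two ortho silyloxy groups.

Step 6
Reactants: 7 ethyl (E)-3-ArA-prop-2-enoate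
Product: 8 (E)-3-ArA-prop-2-en-1-ol
Conditions: iBu2AlH, CH2Cl2, −78 °C; aq. KNaC4H4O6
Reagents that add atoms: none
Why: 1,2-Reduction of a conjugated ester to the allylic alcohol by an aluminium hydride at low temperature, which leaves the alkene and both aryl silyl ethers untouched.

Step 7
Reactants: 8 (E)-3-ArA-prop-2-en-1-ol; 9 methyl chloroformate
Product: 10 (E)-3-ArA-prop-2-enyl methyl carbonate
Conditions: pyridine, CH2Cl2, 0 °C
Reagents that add atoms: none
Why: Acylation of a primary allylic alcohol by a chloroformate (carbonate formation) under basic conditions, which avoids ionisation of the electron-rich cinnamyl system.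

Step 8
Reactants: 10 (E)-3-ArA-prop-2-enyl methyl carbonate
Product: 11 (R)-1-ArA-prop-2-en-1-ol
Conditions: [Ir(cod)Cl]2 (2 mol%), L (4 mol%, catalyst pre-formed with n-PrNH2), KHCO3, THF–H2O, rt
Reagents that add atoms: potassium hydrogencarbonate, [K+].OC([O-])=O
Why: Iridium-catalysed asymmetric allylic substitution with hydrogencarbonate as a hydroxide equivalent, in which the allyl-iridium intermediate is attacked at the aryl-bearing carbon (favoured by the electron-rich ring), the carbonic half-ester loses CO2, and the cyclometalated phosphoramidite directs oxygen to the Re face so that C4 is formed as (R).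

Step 9
Reactants: 4 2-(tert-butyldimethylsilyloxy)-4,5,6-trimethoxybenzaldehyde
Product: 12 ethyl (E)-3-ArB-prop-2-enoate
Conditions: Ph3P=CHCO2Et, toluene, 100 °C
Reagents that add atoms: ethyl (triphenylphosphoranylidene)acetate, CCOC(=O)C=P(c1ccccc1)(c1ccccc1)c1ccccc1
Why: Wittig olefination with a stabilised ylide, neutral towards the aryl silyl ether and (E)-selective.

Step 10
Reactants: 12 ethyl (E)-3-ArB-prop-2-enoate
Product: 13 (E)-3-ArB-prop-2-en-1-ol
Conditions: iBu2AlH, CH2Cl2, −78 °C; aq. KNaC4H4O6
Reagents that add atoms: none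
Why: 1,2-Reduction of the conjugated ester to the allylic alcohol by an aluminium hydride, as in step 6.

Step 11
Reactants: 13 (E)-3-ArB-prop-2-en-1-ol
Product: 14 tert-butyl (E)-3-ArB-prop-2-enyl carbonate
Conditions: Boc2O, 4-(dimethylamino)pyridine (cat.), CH2Cl2, 0 °C to rt
Reagents that add atoms: di-tert-butyl dicarbonate, CC(C)(C)OC(=O)OC(=O)OC(C)(C)C
Why: Nucleophile-catalysed acylation with a dicarbonate (carbonate formation); the tert-butyl carbonate is chosen because the tert-butoxide it releases in step 12 is too hindered to compete with the alkoxide of 11 as a nucleophile.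

Step 12
Reactants: 11 (R)-1-ArA-prop-2-en-1-ol; 14 tert-butyl (E)-3-ArB-prop-2-enyl carbonate
Product: 16 (R)-1-ArA-prop-2-enyl (R)-1-ArB-prop-2-enyl ether, via zinc bis-alkoxide 15 (not isolated)
Conditions: 11, Et2Zn (0.5 equiv), THF, 0 °C; then 14, [Ir(cod)Cl]2 (3 mol%), L (6 mol%, pre-formed with n-PrNH2), THF, rt
Reagents that add atoms: none
Why: Iridium-catalysed asymmetric allylic etherification with a zinc alkoxide, in which the covalent alkoxide 15 attacks the allyl-iridium intermediate from 14 at the aryl-bearing carbon without provoking silyl migration from the neighbouring phenolic oxygens; the same ligand enantiomer as in step 8 directs oxygen to the Re face and sets C4' as (R) under catalyst control, while C4 of 11 is not touched.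

Step 13
Reactants: 16 (R)-1-ArA-prop-2-enyl (R)-1-ArB-prop-2-enyl ether
Product: 18 (3R)-3-ArA-3-[(1R)-1-ArB-3-hydroxypropoxy]propan-1-ol, via bis-borane 17 (not isolated)
Conditions: 9-BBN, THF, 0 °C to rt; then NaBO3·4H2O, H2O, rt
Reagents that add atoms: sodium perborate (NaBO3·4H2O), [Na+].[Na+].O[B-]1(O)OO[B-](O)(O)OO1
Why: Two-fold hydroboration–oxidation, in which the bulky dialkylborane puts boron only on the terminal carbons C2 and C2' (17, boron gamma to the ether oxygen, so no elimination) and mildly basic perborate oxidises the C–B bonds without cleaving the aryl silyl ethers.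

Step 14
Reactants: 18 (3R)-3-ArA-3-[(1R)-1-ArB-3-hydroxypropoxy]propan-1-ol
Product: 19 (3R)-3-ArA-3-[(1R)-1-ArB-3-oxopropoxy]propanal (the dialdehyde)
Conditions: Dess–Martin periodinane, NaHCO3, CH2Cl2, 0 °C to rt; used at once
Reagents that add atoms: none
Why: Dess–Martin oxidation of both primary alcohols under hydrogencarbonate buffer, a neutral method that avoids both acid ionisation of the benzylic ether and base-induced elimination of the beta-alkoxy aldehydes.

Step 15
Reactants: 19 (3R)-3-ArA-3-[(1R)-1-ArB-3-oxopropoxy]propanal; 20 phenylboronic acid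
Product: 22 (1R,3R)-3-ArA-3-[(1R,3R)-1-ArB-3-hydroxy-3-phenylpropoxy]-1-phenylpropan-1-ol, via ethyl(phenyl)zinc 21 (not isolated)
Conditions: 20 (5 equiv), Et2Zn (15 equiv), toluene, 60 °C; then (R)-2-piperidino-1,1,2-triphenylethanol (20 mol%), MeO(CH2CH2O)nMe (cat.), slow addition of 19, toluene, −10 °C; aq. NH4Cl
Reagents that add atoms: none
Why: Boron-to-zinc exchange between 20 and Et2Zn gives the mixed arylzinc 21, and the zinc alkoxide of the amino alcohol binds one molecule of 21 and one aldehyde group in a bimetallic six-membered transition state from which phenyl, the better migrating group, passes to the carbonyl carbon. The closest known reaction is the catalytic enantioselective aryl transfer from an arylboronic acid and Et2Zn to an aliphatic aldehyde, here applied twice in one molecule whose aldehyde groups are seven atoms apart and react independently. No ring is closed in this step. C2 and C2' are each set by the ligand, whose (R) enantiomer sends the aryl group to the Si face of the aldehyde, which for an aldehyde of the type R–CH2–CHO is the (R)-carbinol. The selectivity needed is reagent control over 1,3-induction from the beta-alkoxy centres C4 and C4' and over the unligated background addition; the ether oxygen sits between two ortho-disubstituted aryl groups and is therefore a poor ligand for zinc, and slow addition of 19 at low temperature with the polyether additive keeps the uncatalysed path slow. Because the two (R) centres are related by pseudo-twofold symmetry, both aldehydes meet the catalyst in the same stereochemical situation.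

Step 16
Reactants: 22 (1R,3R)-3-ArA-3-[(1R,3R)-1-ArB-3-hydroxy-3-phenylpropoxy]-1-phenylpropan-1-ol
Product: 23 (1R,3R)-3-[2-hydroxy-4,5-dimethoxy-6-(triisopropylsilyloxy)phenyl]-3-[(1R,3R)-3-hydroxy-1-(2-hydroxy-4,5,6-trimethoxyphenyl)-3-phenylpropoxy]-1-phenylpropan-1-ol
Conditions: Bu4NF (2.2 equiv), AcOH (2.2 equiv), THF, −20 to 0 °C
Reagents that add atoms: none
Why: Fluoride cleavage of aryl silyl ethers under acetic acid buffer, in which the two tert-butyldimethylsilyl groups next to C8–H and C8'–H should react much faster than the triisopropylsilyl group wedged between the C6 methoxy group and C4, and the buffer keeps the phenols protonated so that the C4 alkoxide is not expelled through an ortho-quinone methide.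

Step 17
Reactants: 23 the bis-phenol diol of step 16
Product: 24 (2S,4R)-6,7-dimethoxy-2-phenyl-5-(triisopropylsilyloxy)chroman-4-yl (2S,4R)-5,6,7-trimethoxy-2-phenylchroman-4-yl ether
Conditions: PPh3, DIAD, THF (high dilution), 0 °C to rt
Reagents that add atoms: none
Why: Two-fold intramolecular Mitsunobu etherification, in which each benzylic alcohol is activated as an alkoxyphosphonium ion and displaced by the phenoxide in a 6-exo-tet SN2 closure, so O1–C2 and O1'–C2' form with inversion to (S) (an unsubstituted phenyl group does not favour ionisation) while C4 and C4' stay untouched.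

Step 18
Reactants: 24 the 5-O-triisopropylsilyl ether of the target
Product: 25 beilschmieflavonoid B, (2S,4R)-5-hydroxy-6,7-dimethoxyflavan-4-yl (2S,4R)-5,6,7-trimethoxyflavan-4-yl ether
Conditions: Bu4NF (1.5 equiv), AcOH (1.5 equiv), THF, 0 °C to rt
Reagents that add atoms: none
Why: Fluoride cleavage of the remaining, hindered aryl silyl ether (desilylation), run buffered so that the freed C5 phenol does not expel the C4 ether; no stereocentre is involved.

**Compound list**

1 | 3,4,5-trimethoxyphenol | COc1cc(O)cc(OC)c1OC | starting material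
2 | 2-(hydroxymethyl)-3,4,5-trimethoxyphenol (not isolated) | OCc1c(O)cc(OC)c(OC)c1OC | intermediate
3 | 2-hydroxy-4,5,6-trimethoxybenzaldehyde | O=Cc1c(O)cc(OC)c(OC)c1OC | intermediate
4 | 2-(tert-butyldimethylsilyloxy)-4,5,6-trimethoxybenzaldehyde | O=Cc1c(O[Si](C)(C)C(C)(C)C)cc(OC)c(OC)c1OC | intermediate
5 | 2-(tert-butyldimethylsilyloxy)-6-hydroxy-4,5-dimethoxybenzaldehyde | O=Cc1c(O[Si](C)(C)C(C)(C)C)cc(OC)c(OC)c1O | intermediate
6 | 2-(tert-butyldimethylsilyloxy)-4,5-dimethoxy-6-(triisopropylsilyloxy)benzaldehyde | O=Cc1c(O[Si](C)(C)C(C)(C)C)cc(OC)c(OC)c1O[Si](C(C)C)(C(C)C)C(C)C | intermediate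
7 | ethyl (E)-3-ArA-prop-2-enoate | CCOC(=O)/C=C/c1c(O[Si](C)(C)C(C)(C)C)cc(OC)c(OC)c1O[Si](C(C)C)(C(C)C)C(C)C | intermediate
8 | (E)-3-ArA-prop-2-en-1-ol | OC/C=C/c1c(O[Si](C)(C)C(C)(C)C)cc(OC)c(OC)c1O[Si](C(C)C)(C(C)C)C(C)C | intermediate
9 | methyl chloroformate | COC(=O)Cl | starting material
10 | (E)-3-ArA-prop-2-enyl methyl carbonate | COC(=O)OC/C=C/c1c(O[Si](C)(C)C(C)(C)C)cc(OC)c(OC)c1O[Si](C(C)C)(C(C)C)C(C)C | intermediate
11 | (R)-1-ArA-prop-2-en-1-ol | C=C[C@@H](O)c1c(O[Si](C)(C)C(C)(C)C)cc(OC)c(OC)c1O[Si](C(C)C)(C(C)C)C(C)C | intermediate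
12 | ethyl (E)-3-ArB-prop-2-enoate | CCOC(=O)/C=C/c1c(O[Si](C)(C)C(C)(C)C)cc(OC)c(OC)c1OC | intermediate
13 | (E)-3-ArB-prop-2-en-1-ol | OC/C=C/c1c(O[Si](C)(C)C(C)(C)C)cc(OC)c(OC)c1OC | intermediate
14 | tert-butyl (E)-3-ArB-prop-2-enyl carbonate | CC(C)(C)OC(=O)OC/C=C/c1c(O[Si](C)(C)C(C)(C)C)cc(OC)c(OC)c1OC | intermediate
15 | zinc bis[(R)-1-ArA-prop-2-en-1-olate] (not isolated) | C=C[C@@H](O[Zn]O[C@H](C=C)c1c(O[Si](C)(C)C(C)(C)C)cc(OC)c(OC)c1O[Si](C(C)C)(C(C)C)C(C)C)c1c(O[Si](C)(C)C(C)(C)C)cc(OC)c(OC)c1O[Si](C(C)C)(C(C)C)C(C)C | intermediate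
16 | (R)-1-ArA-prop-2-enyl (R)-1-ArB-prop-2-enyl ether | C=C[C@H](c1c(O[Si](C)(C)C(C)(C)C)cc(OC)c(OC)c1O[Si](C(C)C)(C(C)C)C(C)C)O[C@H](C=C)c1c(O[Si](C)(C)C(C)(C)C)cc(OC)c(OC)c1OC | intermediate
17 | bis-borane: ether 16 with a 9-borabicyclo[3.3.1]nonan-9-yl group on C2 and on C2' (not isolated) | C1CC2CCCC(C1)B2CC[C@H](c1c(O[Si](C)(C)C(C)(C)C)cc(OC)c(OC)c1O[Si](C(C)C)(C(C)C)C(C)C)O[C@@H](c1c(O[Si](C)(C)C(C)(C)C)cc(OC)c(OC)c1OC)CCB1C2CCCC1CCC2 | intermediate
18 | (3R)-3-ArA-3-[(1R)-1-ArB-3-hydroxypropoxy]propan-1-ol | OCC[C@H](c1c(O[Si](C)(C)C(C)(C)C)cc(OC)c(OC)c1O[Si](C(C)C)(C(C)C)C(C)C)O[C@@H](c1c(O[Si](C)(C)C(C)(C)C)cc(OC)c(OC)c1OC)CCO | intermediate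
19 | (3R)-3-ArA-3-[(1R)-1-ArB-3-oxopropoxy]propanal, the (4R,4'R)-dialdehyde | O=CC[C@H](c1c(O[Si](C)(C)C(C)(C)C)cc(OC)c(OC)c1O[Si](C(C)C)(C(C)C)C(C)C)O[C@@H](c1c(O[Si](C)(C)C(C)(C)C)cc(OC)c(OC)c1OC)CC=O | intermediate
20 | phenylboronic acid | OB(O)c1ccccc1 | starting material
21 | ethyl(phenyl)zinc (not isolated) | CC[Zn]c1ccccc1 | intermediate
22 | (1R,3R)-3-ArA-3-[(1R,3R)-1-ArB-3-hydroxy-3-phenylpropoxy]-1-phenylpropan-1-ol, the (2R,4R,2'R,4'R)-diol | O[C@@H](c1ccccc1)C[C@H](c1c(O[Si](C)(C)C(C)(C)C)cc(OC)c(OC)c1O[Si](C(C)C)(C(C)C)C(C)C)O[C@@H](c1c(O[Si](C)(C)C(C)(C)C)cc(OC)c(OC)c1OC)C[C@@H](O)c1ccccc1 | intermediate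
23 | bis-phenol diol: 22 with both tert-butyldimethylsilyl groups replaced by hydrogen | O[C@@H](c1ccccc1)C[C@H](c1c(O)cc(OC)c(OC)c1O[Si](C(C)C)(C(C)C)C(C)C)O[C@@H](c1c(O)cc(OC)c(OC)c1OC)C[C@@H](O)c1ccccc1 | intermediate
24 | (2S,4R)-6,7-dimethoxy-2-phenyl-5-(triisopropylsilyloxy)chroman-4-yl (2S,4R)-5,6,7-trimethoxy-2-phenylchroman-4-yl ether | COc1cc2c(c(O[Si](C(C)C)(C(C)C)C(C)C)c1OC)[C@H](O[C@@H]1C[C@@H](c3ccccc3)Oc3cc(OC)c(OC)c(OC)c31)C[C@@H](c1ccccc1)O2 | intermediate
25 | beilschmieflavonoid B | COc1cc2c(c(O)c1OC)[C@H](O[C@@H]1C[C@@H](c3ccccc3)Oc3cc(OC)c(OC)c(OC)c31)C[C@@H](c1ccccc1)O2 | target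

**Step count**

Total: 18 steps. Longest linear sequence: 15 steps (steps 1–8 and 12–18).

**Steps most likely to fail**

Step 12. The risk is attack of the bulky zinc alkoxide at the unsubstituted allyl carbon (linear ether), slow turnover caused by the two ortho substituents of the allyl unit, or erosion of catalyst control by the resident (R) centre. The fallback replaces catalyst-controlled substitution by a stereospecific one. It sets out from 13 (and uses 11): acylation of 13 with 9 and pyridine would give the linear methyl carbonate F1, which under the conditions of step 8 should give the (R)-allylic alcohol F2. A second acylation with 9 gives the branched (R)-methyl carbonate F3, used crude and cold. The copper alkoxide of 11 (LiN(SiMe3)2 at −78 °C, then CuI at once, THF) would then displace the carbonate of F3 under RhCl(PPh3)3/P(OMe)3 catalysis. This rhodium-catalysed allylic etherification is known to substitute at the carbon that carried the leaving group with net retention, so the (R) centre of F3 becomes C4' and the sequence returns to the route at 16.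

Step 15. The risk is poor facial selectivity at one or both aldehydes (1,3-induction or zinc chelation by the ether oxygen overriding the ligand), competing ethyl transfer, or loss of the C4 alkoxide by elimination. The fallback sets the carbinol centres by ketone reduction instead of during C–C bond formation. It sets out from 19: PhMgBr (THF, −78 °C) would give the C2/C2'-epimeric diol mixture F4, and Dess–Martin oxidation (NaHCO3 buffer) the diketone F5. Corey–Bakshi–Shibata reduction of F5 with (S)-1-methyl-3,3-diphenyltetrahydro-1H,3H-pyrrolo[1,2-c][1,3,2]oxazaborole and BH3·SMe2 at −20 °C should deliver hydride to each aryl alkyl ketone from the face that gives the (R)-carbinol, and the sequence returns to the route at 22. The same C2–phenyl bonds are formed from the same dialdehyde, only without stereocontrol at that stage.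

Step 16. The risk is partial loss of the triisopropylsilyl group, after which either phenol of ring A could close the pyran ring in step 17, or base-induced loss of the C4 ether through an ortho-quinone methide. The fallback activates the alcohols first and unmasks the phenols last. It sets out from 22: MsCl and Et3N (CH2Cl2, −20 °C) would give the bis-mesylate F6 with the carbinol configuration retained. CsF in DMF at 0 °C then removes the two tert-butyldimethylsilyl groups, and each phenoxide should displace the neighbouring benzylic mesylate at once (SN2, inversion to 2S), returning to the route at 24. Because each electrophile is consumed as soon as the less hindered phenoxide appears, later loss of the triisopropylsilyl group cannot misdirect the ring closure.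

Further compounds
F1 | step 12 | (E)-3-ArB-prop-2-enyl methyl carbonate | COC(=O)OC/C=C/c1c(O[Si](C)(C)C(C)(C)C)cc(OC)c(OC)c1OC
F2 | step 12 | (R)-1-ArB-prop-2-en-1-ol | C=C[C@@H](O)c1c(O[Si](C)(C)C(C)(C)C)cc(OC)c(OC)c1OC
F3 | step 12 | (R)-1-ArB-prop-2-enyl methyl carbonate | C=C[C@@H](OC(=O)OC)c1c(O[Si](C)(C)C(C)(C)C)cc(OC)c(OC)c1OC
F4 | step 15 | (3R)-3-ArA-3-[(1R)-1-ArB-3-hydroxy-3-phenylpropoxy]-1-phenylpropan-1-ol as a mixture of epimers at C2 and C2' | OC(c1ccccc1)C[C@H](c1c(O[Si](C)(C)C(C)(C)C)cc(OC)c(OC)c1O[Si](C(C)C)(C(C)C)C(C)C)O[C@@H](c1c(O[Si](C)(C)C(C)(C)C)cc(OC)c(OC)c1OC)CC(O)c1ccccc1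
F5 | step 15 | (3R)-3-ArA-3-[(1R)-1-ArB-3-oxo-3-phenylpropoxy]-1-phenylpropan-1-one | O=C(c1ccccc1)C[C@H](c1c(O[Si](C)(C)C(C)(C)C)cc(OC)c(OC)c1O[Si](C(C)C)(C(C)C)C(C)C)O[C@@H](c1c(O[Si](C)(C)C(C)(C)C)cc(OC)c(OC)c1OC)CC(=O)c1ccccc1
F6 | step 16 | bis(methanesulfonate) of diol 22 at the C2 and C2' oxygens, (2R,4R,2'R,4'R) | CS(=O)(=O)O[C@@H](c1ccccc1)C[C@H](c1c(O[Si](C)(C)C(C)(C)C)cc(OC)c(OC)c1O[Si](C(C)C)(C(C)C)C(C)C)O[C@@H](c1c(O[Si](C)(C)C(C)(C)C)cc(OC)c(OC)c1OC)C[C@@H](OS(C)(=O)=O)c1ccccc1
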